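(Readings and results stem from a simulated flask on assumed constants; the scatter is artificial.)

Age is the measure here. The flasks below hold the same charges for the same time and differ in how and how cold the species go in.

| flask | starting complex | incoming ligand | leaving ligand | temperature | remark | time |
|---|---|---|---|---|---|---|
| cedar | 0.10 M | 0.30 M | 0.20 M | 20 °C | run made earlier |  |
| ash | 0.10 M | 0.42 M | 0.20 M | 31 °C | run made earlier |  |
| oak | 0.10 M | 0.66 M | 0.20 M | 20 °C | run made earlier |  |
| summer | 0.10 M | 0.300 M | 0.200 M | 25 °C | everything together at the start | 5.0 min |
| autumn | 0.10 M | 0.300 M (fed, over 3.0 min) | 0.200 M |  | the addition at 5 °C, then warmed to 25 °C; the feed brings no volume worth counting | 5.0 min |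
| winter | 0.10 M (in portions, 3, over 3.0 min) | 0.300 M | 0.200 M | 25 °C | first portion at the start, last at 3.0 min | 5.0 min |
| dusk | 0.10 M (fed, over 3.0 min) | 0.300 M | 0.200 M | 25 °C | all else is in the flask from the start; the feed brings no volume worth counting | 5.0 min |

- cedar (time / min: complex with three exchanged / %, side product / %): 1.00: 60.9, 12.1; 2.00: 53.3, 33.2; 3.00: 40.3, 51.3; 4.00: 30.8, 63.4; 5.00: 23.0, 70.4
- ash (time / min: complex with three exchanged / %, side product / %): 1.00: 51.7, 47.2; 2.00: 25.8, 72.5; 3.00: 11.7, 88.0; 4.00: 7.4, 92.9; 5.00: 1.9, 96.4
- oak (time / min: complex with three exchanged / %, side product / %): 0.417: 87.0, 9.6; 1.33: 67.6, 36.7; 2.50: 41.4, 56.6; 4.00: 24.1, 76.2; 5.00: 18.0, 83.4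

(scatter of a reading: 1 percentage point)

1. the flask that comes out highest in share of complex with three exchanged in complex with three exchanged plus side product, or "all alike" when all lie within 1.5 percentage points (summer / autumn / winter / dusk / all alike)
2. share of complex with three exchanged in complex with three exchanged plus side product at the end, summer
3. share of complex with three exchanged in complex with three exchanged plus side product at the end, autumn
4. share of complex with three exchanged in complex with three exchanged plus side product at the end, winter
5. share of complex with three exchanged in complex with three exchanged plus side product at the end, dusk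



Late in the oak run, with incoming ligand at 0.66 M against 0.10 M of starting complex, complex with three exchanged falls from 41.4 % to 18.0 %, which reads as 0.333 min⁻¹ at 20 °C. The ash run reads 0.743 min⁻¹ at 31 °C. Interpolating the logarithm gives 0.480 min⁻¹ at 25 °C: the ageing constant, the pseudo-first-order rate constant of the loss of complex with three exchanged to side product.

My reckoning freezes this constant, so material of one age keeps the share exp(−constant × age), where age is the time since the start of its exchange less a lag, and a flask with a spread of ages has the mean of that exponential over its charge. The cedar run's last share, taken as one age, gives an age of 4.21 min, hence a lag of 0.794 min, which I carry over unchanged. Summer then gives 13.3 %. Winter's portions, entering 1.50 min apart, average to 32.2 %, and dusk, fed steadily over 3.0 min, averages to 29.7 %. In autumn the constant extrapolates to 0.112 min⁻¹ at 5 °C, so I count only the warm 2.00 min, which gives 38.3 %, the highest of my figures.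

The forecast names autumn, with 13 % for summer, 47 % for autumn, 27 % for winter and 26 % for dusk, its autumn “leaving about 2 min or less at 25 °C”. The flasks give 13.0 % in summer, 40.4 % in autumn, 29.1 % in winter and 27.1 % in dusk, so autumn stands highest.

    starting complex + incoming ligand → leaving ligand + complex with one exchanged (k = 1.50 L mol⁻¹ s⁻¹, Ea = 43.0 kJ mol⁻¹)
    complex with one exchanged + incoming ligand → leaving ligand + complex with two exchanged (k = 0.450 L mol⁻¹ s⁻¹, Ea = 36.0 kJ mol⁻¹)
    complex with two exchanged + incoming ligand → leaving ligand + complex with three exchanged (k = 2.00 L mol⁻¹ s⁻¹, Ea = 58.0 kJ mol⁻¹)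
    leaving ligand + complex with three exchanged → side product (k = 0.0190 L mol⁻¹ s⁻¹, Ea = 52.0 kJ mol⁻¹)
    (constants at 25 °C)

Through the ageing constant, autumn's share equals that of a single age of 1.89 min and dusk's that of a single age of 2.72 min. In summer, the side step at charged [leaving ligand] has a half-life of 3.0 min, twice the 1.44 min that the ageing constant gives. At 2.50 min, summer holds [leaving ligand] at 214 % of its charge.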